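The central phloroglucinol ring (ring B) is the point of disconnection. Its carbons alternate between oxygen-bearing (C1, C3, C5) and bromine- or carbon-bearing (C2, C4, C6), and the two arylmethyl groups at C4 and C6 flank the C5 oxygen. A thermal benzannulation joins a 2-arylmethyl-3-methoxycyclobutenone to a methyl ynol ether carrying the same arylmethyl group. One operation forms three C–C bonds and closes ring B as a 2,4-dibenzyl-3,5-dimethoxyphenol with one free position left for bromine. One ynol ether, built from 5-bromovanillin, serves as the alkyne and, after ketene cycloaddition, as the cyclobutenone; its O-methyl group (no β-hydrogen) cannot be lost as an alkene on heating.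

Key step: step 8

Remark: the target is achiral, so no stereocentre has to be set. Ring B is numbered as in the target name throughout (O on C1, C3, C5; Br on C2; arylmethyl on C4 and C6), which differs from the locants in the systematic name of 17. Methoxyacetylene is not assumed to be purchasable, so its lithium salt is generated in the flask.

Step 1
Reactants: 1 5-bromovanillin
Product: 2 2,3-dibromo-4-hydroxy-5-methoxybenzaldehyde
Conditions: Br2, Fe powder (cat.), AcOH, rt → 60 °C
Reagents that add atoms: bromine, BrBr
Why: Electrophilic aromatic bromination; the positions ortho and para to the hydroxyl are blocked, so the methoxy group should direct the second bromine to the free carbon para to it (C2, next to the first bromine), which gives the 2,3-dibromo pattern of the outer rings.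

Step 2
Reactants: 2 2,3-dibromo-4-hydroxy-5-methoxybenzaldehyde
Product: 3 2,3-dibromo-4,5-dimethoxybenzaldehyde
Conditions: MeI, K2CO3, DMF, rt
Reagents that add atoms: iodomethane, CI
Why: Williamson O-methylation of the phenoxide, to which the aldehyde and the aryl bromides are inert.

Step 3
Reactants: 3 2,3-dibromo-4,5-dimethoxybenzaldehyde
Product: 4 (2,3-dibromo-4,5-dimethoxyphenyl)methanol
Conditions: NaBH4, MeOH–THF, 0 °C
Reagents that add atoms: none
Why: Borohydride reduction of the aldehyde, which leaves aryl bromides and methyl ethers untouched.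

Step 4
Reactants: 4 (2,3-dibromo-4,5-dimethoxyphenyl)methanol
Product: 5 2,3-dibromo-1-(bromomethyl)-4,5-dimethoxybenzene
Conditions: PBr3, CH2Cl2, 0 °C → rt
Reagents that add atoms: phosphorus tribromide, BrP(Br)Br
Why: Conversion of a benzylic alcohol into the bromide by SN2 displacement on its bromophosphite, a routine reaction for electron-rich benzyl alcohols.

Step 5
Reactants: 5 2,3-dibromo-1-(bromomethyl)-4,5-dimethoxybenzene; 6 2-chloro-1,1-dimethoxyethane
Product: 8 3-(2,3-dibromo-4,5-dimethoxyphenyl)-1-methoxyprop-1-yne, via lithium methoxyacetylide 7 (not isolated)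
Conditions: 6 (2 equiv), LiNEt2 (from n-BuLi and Et2NH; 2.9 equiv per 6), THF, 0 °C; then 5, DMPU, −40 → 0 °C; NaHCO3 work-up
Reagents that add atoms: none
Why: Twofold elimination (methanol, then HCl) from the chloroacetal by the lithium amide gives the alkoxyacetylide, and its SN2 alkylation by the benzylic bromide in the presence of DMPU is the standard entry to 1-alkoxy-1-alkynes; the amide is kept in slight deficit and no alkyllithium remains when 5 is added, so the aryl bromides should not be metalated.

Step 6
Reactants: 8 3-(2,3-dibromo-4,5-dimethoxyphenyl)-1-methoxyprop-1-yne; 9 trichloroacetyl chloride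
Product: 11 4,4-dichloro-2-(2,3-dibromo-4,5-dimethoxybenzyl)-3-methoxycyclobut-2-en-1-one, via dichloroketene 10 (not isolated)
Conditions: Zn–Cu couple, DME, Et2O, rt, slow addition of 9
Reagents that add atoms: none
Why: [2+2] cycloaddition of dichloroketene (made by zinc dechlorination of the acid chloride) with the electron-rich alkyne, in which the arylmethyl-substituted alkyne carbon, the electron-rich end β to oxygen, attacks the ketene carbonyl carbon so that the methoxy group ends next to the CCl2 carbon; DME binds ZnCl2 and protects the acid-sensitive ynol ether.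

Step 7
Reactants: 11 4,4-dichloro-2-(2,3-dibromo-4,5-dimethoxybenzyl)-3-methoxycyclobut-2-en-1-one
Product: 12 2-(2,3-dibromo-4,5-dimethoxybenzyl)-3-methoxycyclobut-2-en-1-one
Conditions: Zn dust, AcOH, TMEDA, MeOH, 0 °C → rt
Reagents that add atoms: none
Why: Buffered zinc reduction of an α,α-dichloroketone, the standard dechlorination of 4,4-dichlorocyclobutenones; aryl C–Br bonds do not react with zinc at this temperature, and methanol as solvent makes any alkoxy exchange at the vinylogous ester degenerate.

Step 8
Reactants: 12 2-(2,3-dibromo-4,5-dimethoxybenzyl)-3-methoxycyclobut-2-en-1-one; 8 3-(2,3-dibromo-4,5-dimethoxyphenyl)-1-methoxyprop-1-yne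
Product: 17 2,4-bis(2,3-dibromo-4,5-dimethoxybenzyl)-3,5-dimethoxyphenol, via vinylketene 13 (not isolated), via 4-vinylcyclobutenone 14 (not isolated), via dienylketene 15 (not isolated), via cyclohexadienone 16 (not isolated)
Conditions: 8 (1.5 equiv), degassed PhMe, sealed tube, 110 → 150 °C
Reagents that add atoms: none
Why: Danheiser benzannulation of a cyclobutenone with an alkoxyalkyne, run as a purely thermal cascade of four pericyclic events: conrotatory 4π opening of 12 to vinylketene 13, [2+2] cycloaddition of the ketene C=C bond of 13 with 8 to 4-vinylcyclobutenone 14, a second 4π opening to dienylketene 15, and disrotatory 6π electrocyclisation to dienone 16, which enolises to 17. With ring B numbered as in the target, 12 supplies C1 (carbonyl), C4, C3 and C2 and 8 supplies C6 and C5; the new bonds are C1–C6 and C4–C5 from the cycloaddition and C1–C2 from the 6π step, which is the ring-closing event (thermal 6π electrocyclic closure of a triene whose six atoms are all sp2). The one selectivity needed is the orientation of the [2+2] step: the oxygen lone pair makes the arylmethyl-substituted alkyne carbon the electron-rich terminus, so it attacks the electrophilic ketene carbon C1 and the methoxy carbon of the alkyne ends at C5 between the two arylmethyl groups. No stereocentre survives, since the quaternary carbon of racemic 14 becomes sp2 on ring opening, and a dienylketene of the wrong double-bond geometry can return through 14 until the cyclisable isomer 15 is drained by ring closure. The closest known reaction with this oxygen pattern is the thermal union of 3-alkoxycyclobutenones with 1-alkoxyalkynes to 3,5-dialkoxyphenols; a vinylogous-ester cyclobutenone opens less readily than a 3-alkyl one, so the alkyne must survive prolonged heating, which the methyl ether (no retro-ene route to a ketene) should do. No metal, acid or base is present, so the four aryl C–Br bonds and the benzylic CH2 groups should be untouched.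

Step 9
Reactants: 17 2,4-bis(2,3-dibromo-4,5-dimethoxybenzyl)-3,5-dimethoxyphenol
Product: 18 2-bromo-4,6-bis(2,3-dibromo-4,5-dimethoxybenzyl)-3,5-dimethoxyphenol
Conditions: NBS (1.0 equiv), CH2Cl2, −78 → 0 °C, dark
Reagents that add atoms: N-bromosuccinimide, O=C1CCC(=O)N1Br
Why: Electrophilic aromatic bromination; of the three aromatic C–H positions only C2 of ring B lies ortho to the free hydroxyl and to a methoxy group, whereas the single C–H of each outer ring sits on a ring deactivated by two bromines, so one equivalent of NBS should brominate ring B alone.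

Step 10
Reactants: 18 2-bromo-4,6-bis(2,3-dibromo-4,5-dimethoxybenzyl)-3,5-dimethoxyphenol
Product: 19 Vidalol B (2-bromo-4,6-bis(2,3-dibromo-4,5-dihydroxybenzyl)benzene-1,3,5-triol)
Conditions: BBr3 (excess), CH2Cl2, −78 °C → rt; then H2O
Reagents that add atoms: none
Why: Lewis-acid cleavage of aryl methyl ethers by BBr3 (bromide attack on the methyl group of the O–B complex), which should remove all six methyl groups without affecting aryl bromides or the diarylmethane links.

Compound list
1 | 5-bromovanillin (3-bromo-4-hydroxy-5-methoxybenzaldehyde) | COc1cc(C=O)cc(Br)c1O | starting material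
2 | 2,3-dibromo-4-hydroxy-5-methoxybenzaldehyde | COc1cc(C=O)c(Br)c(Br)c1O | intermediate
3 | 2,3-dibromo-4,5-dimethoxybenzaldehyde | COc1cc(C=O)c(Br)c(Br)c1OC | intermediate
4 | (2,3-dibromo-4,5-dimethoxyphenyl)methanol | COc1cc(CO)c(Br)c(Br)c1OC | intermediate
5 | 2,3-dibromo-1-(bromomethyl)-4,5-dimethoxybenzene | COc1cc(CBr)c(Br)c(Br)c1OC | intermediate
6 | 2-chloro-1,1-dimethoxyethane (chloroacetaldehyde dimethyl acetal) | COC(CCl)OC | starting material
7 | lithium methoxyacetylide (not isolated) | [Li]C#COC | intermediate
8 | 3-(2,3-dibromo-4,5-dimethoxyphenyl)-1-methoxyprop-1-yne | COC#CCc1cc(OC)c(OC)c(Br)c1Br | intermediate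
9 | trichloroacetyl chloride | ClC(=O)C(Cl)(Cl)Cl | starting material
10 | dichloroketene (not isolated) | O=C=C(Cl)Cl | intermediate
11 | 4,4-dichloro-2-(2,3-dibromo-4,5-dimethoxybenzyl)-3-methoxycyclobut-2-en-1-one | COC1=C(Cc2cc(OC)c(OC)c(Br)c2Br)C(=O)C1(Cl)Cl | intermediate
12 | 2-(2,3-dibromo-4,5-dimethoxybenzyl)-3-methoxycyclobut-2-en-1-one | COC1=C(Cc2cc(OC)c(OC)c(Br)c2Br)C(=O)C1 | intermediate
13 | 2-(2,3-dibromo-4,5-dimethoxybenzyl)-3-methoxybuta-1,3-dien-1-one (vinylketene, not isolated) | C=C(OC)C(Cc1cc(OC)c(OC)c(Br)c1Br)=C=O | intermediate
14 | 2,4-bis(2,3-dibromo-4,5-dimethoxybenzyl)-3-methoxy-4-(1-methoxyvinyl)cyclobut-2-en-1-one (racemic, not isolated) | C=C(OC)C1(Cc2cc(OC)c(OC)c(Br)c2Br)C(OC)=C(Cc2cc(OC)c(OC)c(Br)c2Br)C1=O | intermediate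
15 | (3E)-2,4-bis(2,3-dibromo-4,5-dimethoxybenzyl)-3,5-dimethoxyhexa-1,3,5-trien-1-one (dienylketene, ketene and vinyl groups cis, not isolated) | O=C=C(Cc1cc(OC)c(OC)c(Br)c1Br)/C(OC)=C(\C(OC)=C)Cc1cc(OC)c(OC)c(Br)c1Br | intermediate
16 | 2,4-bis(2,3-dibromo-4,5-dimethoxybenzyl)-3,5-dimethoxycyclohexa-2,4-dien-1-one (not isolated) | O=C1CC(OC)=C(Cc2cc(OC)c(OC)c(Br)c2Br)C(OC)=C1Cc1cc(OC)c(OC)c(Br)c1Br | intermediate
17 | 2,4-bis(2,3-dibromo-4,5-dimethoxybenzyl)-3,5-dimethoxyphenol | COc1cc(O)c(Cc2cc(OC)c(OC)c(Br)c2Br)c(OC)c1Cc1cc(OC)c(OC)c(Br)c1Br | intermediate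
18 | 2-bromo-4,6-bis(2,3-dibromo-4,5-dimethoxybenzyl)-3,5-dimethoxyphenol | COc1c(Br)c(O)c(Cc2cc(OC)c(OC)c(Br)c2Br)c(OC)c1Cc1cc(OC)c(OC)c(Br)c1Br | intermediate
19 | Vidalol B, 2-bromo-4,6-bis(2,3-dibromo-4,5-dihydroxybenzyl)benzene-1,3,5-triol | Oc1cc(Cc2c(O)c(Br)c(O)c(Cc3cc(O)c(O)c(Br)c3Br)c2O)c(Br)c(Br)c1O | target

Total step count: 10. Longest linear sequence: 10 steps (1 → 19); compound 8 is used twice, in step 6 and in step 8.

Steps most likely to fail

Step 8. The vinylogous-ester cyclobutenone may open so slowly that the ynol ether oligomerises first. The cascade may also stall at the vinylcyclobutenone stage, or the product phenol may be acylated by ketene intermediates. The fallback abandons the annulation and builds ring B from a preformed arene. It sets out from alcohol 4 and comes back at target 19. Twofold Friedel–Crafts benzylation of commercial 1,3,5-trimethoxybenzene with 4 (2 equiv, catalytic TfOH, CH2Cl2) should give 2,4-bis(2,3-dibromo-4,5-dimethoxybenzyl)-1,3,5-trimethoxybenzene F1. NBS should then brominate the last free position of the central ring to give 2-bromo-4,6-bis(2,3-dibromo-4,5-dimethoxybenzyl)-1,3,5-trimethoxybenzene F2. BBr3 in CH2Cl2 should cleave its seven methyl ethers to 19.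

Step 6. Lewis-acidic zinc salts may hydrate or polymerise the ynol ether during the cycloaddition, and the chlorines then have to be removed without hydrolysing the vinylogous ester. The fallback replaces dichloroketene by the parent ketene and so removes the need for dechlorination. It sets out from 8 and comes back at 12, bypassing 11 and step 7. Ketene F3 is generated in the flask from acetyl chloride and Et3N (MeCN, 0 °C → rt) in the presence of 8, and the [2+2] cycloaddition with the same orientation should give 12 directly.

Step 5. Diethylamine and lithium methoxide in the pot may compete with the acetylide for the benzylic bromide, and residual base may isomerise the propargylic ynol ether to an allenyl ether. The fallback separates acetylene formation from alkylation. It sets out from 6 and comes back at 7 and then 8. Treatment of 6 with NaNH2 in liquid NH3, aqueous quench and distillation should give methoxyacetylene F4, a low-boiling liquid that is kept as a cold THF solution. Deprotonation with slightly less than one equivalent of n-BuLi at −78 °C gives 7 free of amine and alkoxide, and alkylation with 5 in THF–DMPU then gives 8.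

Further compounds
F1 | step 8 | 2,4-bis(2,3-dibromo-4,5-dimethoxybenzyl)-1,3,5-trimethoxybenzene | COc1cc(OC)c(Cc2cc(OC)c(OC)c(Br)c2Br)c(OC)c1Cc1cc(OC)c(OC)c(Br)c1Br
F2 | step 8 | 2-bromo-4,6-bis(2,3-dibromo-4,5-dimethoxybenzyl)-1,3,5-trimethoxybenzene | COc1c(Br)c(OC)c(Cc2cc(OC)c(OC)c(Br)c2Br)c(OC)c1Cc1cc(OC)c(OC)c(Br)c1Br
F3 | step 6 | ketene | C=C=O
F4 | step 5 | methoxyacetylene | COC#C
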